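**Retrosynthetic overview**

1. Quinoline numbering is used: ring A is the pyridine ring (N-1, C-2, C-3, C-4, C-4a, C-8a) and ring B is the carbocycle (C-4a, C-5, C-6, C-7, C-8, C-8a). The only stereocentre is the quaternary C-6, which is S in the target.
2. The formamide is made last from secondary amine 13. The C-5 and C-8 methylenes of 13 come from a C-5 ketone (Wolff–Kishner) and a C-8 tert-butyl ester (decarboxylation), that is, from keto ester 9.
3. Key disconnection: ring B of 9 is cut at C-6–C-7 and C-8–C-8a. This gives tert-butyl acrylate 7 (C-7 and C-8) and the acyclic, racemic α-aryl ketone 6. In the forward direction it is a catalytic asymmetric Michael addition at C-6, followed in the same flask by SNAr at C-8a.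
4. Enabling feature: C-6 is benzylic and joined to ring A only through C-5. A temporary C-5 carbonyl therefore makes C-6 an enolate carbon and, together with N-1, makes a chlorine-bearing C-8a an SNAr site. C-6 and C-8a stand 1,4 to each other, which is the span of a two-carbon Michael acceptor.
5. Ketone 6 comes from amide 1 and benzyl chloride 2 (via ketone 4) and bromide 5. Ring A and the arene are bought; ring B is the only ring made (step 3).

Key step: step 3

Remark: the sense of induction of the cinchona-derived ammonium salt in step 3 cannot be predicted with certainty; the route is written for whichever pseudoenantiomer (cinchonine- or cinchonidine-derived) gives the 6S series.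

**Step 1**
Reactants: 1 2-chloro-N-methoxy-N-methylpyridine-3-carboxamide; 2 4-(chloromethyl)-1,2-dimethoxybenzene
Product: 4 1-(2-chloropyridin-3-yl)-2-(3,4-dimethoxyphenyl)ethan-1-one, via benzylic Grignard reagent 3 (not isolated)
Conditions: 2, Mg turnings (I2 cat.), THF, 0 °C; then 1, THF, −20 → 0 °C; aq NH4Cl
Reagents that add atoms: none
Why: Weinreb ketone synthesis, in which the benzylic Grignard reagent should add once to the N-methoxy-N-methylamide to give a chelated tetrahedral intermediate that releases the ketone only on work-up, while the ring chloride is left alone at low temperature.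

**Step 2**
Reactants: 4 1-(2-chloropyridin-3-yl)-2-(3,4-dimethoxyphenyl)ethan-1-one; 5 tert-butyl N-(2-bromoethyl)-N-methylcarbamate
Product: 6 tert-butyl N-[4-(2-chloropyridin-3-yl)-3-(3,4-dimethoxyphenyl)-4-oxobutyl]-N-methylcarbamate (racemic)
Conditions: NaH, DMF, 0 °C; then 5, NaI (10 mol %), 0 °C → rt
Reagents that add atoms: none
Why: Enolate C-alkylation (SN2, with Finkelstein activation of the bromide) of the doubly activated methylene of 4, which should stop after one alkylation because the remaining tertiary C–H is hindered and less acidic; the new stereocentre is racemic and is erased by enolisation in step 3.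

**Step 3**
Reactants: 6 tert-butyl N-[4-(2-chloropyridin-3-yl)-3-(3,4-dimethoxyphenyl)-4-oxobutyl]-N-methylcarbamate (racemic); 7 tert-butyl prop-2-enoate
Product: 9 tert-butyl (6S)-6-{2-[(tert-butoxycarbonyl)(methyl)amino]ethyl}-6-(3,4-dimethoxyphenyl)-5-oxo-5,6,7,8-tetrahydroquinoline-8-carboxylate (both C-8 epimers), via Michael adduct 8 (not isolated)
Conditions: 7 (1.1 equiv), N-[4-(trifluoromethyl)benzyl]cinchoninium bromide (10 mol %), Cs2CO3 (solid), toluene, −20 °C; then KN(SiMe3)2 (2.2 equiv), THF, −40 → 0 °C; aq NH4Cl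
Reagents that add atoms: none
Why: Proposed new method: Cs2CO3 deprotonates racemic 6 at C-6, the prochiral tetrasubstituted enolate is carried into toluene as a tight ion pair with the cinchoninium cation and adds through C-6 to acrylate 7 (Michael addition, C-6–C-7 bond, adduct 8), after which KN(SiMe3)2 forms the ester enolate of 8, whose C-8 attacks chlorine-bearing C-8a by addition–elimination (SNAr, C-8–C-8a bond). The closest known reaction types are the phase-transfer alkylations and Michael additions of cyclic α-aryl ketones (2-aryl-1-indanones, 2-arylcyclohexanones) under cinchona-derived ammonium salts, which give quaternary α-aryl ketones, and the racemic tandem Michael–SNAr annulation of ortho-halogenated aryl ketones; new are the acyclic, fully substituted α-aryl ketone enolate as prochiral partner and the joining of both events in one flask. Ring B closes in a 6-exo-trig mode at C-8a through an anionic σ-adduct whose charge rests on N-1 and on the C-5 carbonyl oxygen, then chloride leaves. C-6 is set by the catalyst, which shields one face of the ion-paired enolate, so that both enantiomers of 6 converge on one product; C-8 is formed without control and is erased in step 4. The step needs C- over O-alkylation (soft acceptor, non-polar medium), enantioface selectivity (tight ion pair, low temperature, insoluble base that suppresses the uncatalysed pathway) and a ring closure that outruns retro-Michael cleavage of the ester enolate, which the double activation of C-8a by N-1 and the ortho acyl group and the six-membered transition state should secure.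

**Step 4**
Reactants: 9 tert-butyl (6S)-6-{2-[(tert-butoxycarbonyl)(methyl)amino]ethyl}-6-(3,4-dimethoxyphenyl)-5-oxo-5,6,7,8-tetrahydroquinoline-8-carboxylate (both C-8 epimers)
Product: 11 (6S)-6-(3,4-dimethoxyphenyl)-6-[2-(methylamino)ethyl]-7,8-dihydroquinolin-5(6H)-one, via amino acid 10 (not isolated)
Conditions: TFA, CH2Cl2, 0 °C → rt; evaporate; then aq NaHCO3 (to pH 7), 1,4-dioxane, 80 °C
Reagents that add atoms: none
Why: Acidolysis of both tert-butyl groups (carbamate and ester) followed by thermal decarboxylation of the resulting 2-pyridylacetic acid through its zwitterion, a reaction that should run readily once the acid is neutralised; quaternary C-6 is not touched.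

**Step 5**
Reactants: 11 (6S)-6-(3,4-dimethoxyphenyl)-6-[2-(methylamino)ethyl]-7,8-dihydroquinolin-5(6H)-one
Product: 13 2-[(6S)-6-(3,4-dimethoxyphenyl)-5,6,7,8-tetrahydroquinolin-6-yl]-N-methylethan-1-amine, via hydrazone 12 (not isolated)
Conditions: N2H4·H2O, diethylene glycol, 130 °C; then KOH, 195 °C (water distilled off)
Reagents that add atoms: none
Why: Wolff–Kishner reduction in a high-boiling glycol, in which the electron-poor pyridyl ketone should form the hydrazone before base is added and then lose N2 to leave the C-5 methylene; C-6 carries no hydrogen and cannot epimerise.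

**Step 6**
Reactants: 13 2-[(6S)-6-(3,4-dimethoxyphenyl)-5,6,7,8-tetrahydroquinolin-6-yl]-N-methylethan-1-amine
Product: 14 N-{2-[(6S)-6-(3,4-dimethoxyphenyl)-5,6,7,8-tetrahydroquinolin-6-yl]ethyl}-N-methylformamide
Conditions: HCO2Et (neat), 80 °C, sealed vessel
Reagents that add atoms: ethyl formate, CCOC=O
Why: N-Formylation of the secondary amine by aminolysis of ethyl formate, which should leave the pyridine nitrogen and the aryl ethers untouched.

**Compound list**

1 | 2-chloro-N-methoxy-N-methylpyridine-3-carboxamide | CON(C)C(=O)c1cccnc1Cl | starting material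
2 | 4-(chloromethyl)-1,2-dimethoxybenzene | COc1ccc(CCl)cc1OC | starting material
3 | (3,4-dimethoxybenzyl)magnesium chloride | COc1ccc(C[Mg]Cl)cc1OC | intermediate
4 | 1-(2-chloropyridin-3-yl)-2-(3,4-dimethoxyphenyl)ethan-1-one | COc1ccc(CC(=O)c2cccnc2Cl)cc1OC | intermediate
5 | tert-butyl N-(2-bromoethyl)-N-methylcarbamate | CN(CCBr)C(=O)OC(C)(C)C | starting material
6 | tert-butyl N-[4-(2-chloropyridin-3-yl)-3-(3,4-dimethoxyphenyl)-4-oxobutyl]-N-methylcarbamate (racemic) | COc1ccc(C(CCN(C)C(=O)OC(C)(C)C)C(=O)c2cccnc2Cl)cc1OC | intermediate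
7 | tert-butyl prop-2-enoate | C=CC(=O)OC(C)(C)C | starting material
8 | tert-butyl (4S)-6-[(tert-butoxycarbonyl)(methyl)amino]-4-(2-chloropyridine-3-carbonyl)-4-(3,4-dimethoxyphenyl)hexanoate | COc1ccc([C@@](C(=O)c2cccnc2Cl)(CCN(C)C(=O)OC(C)(C)C)CCC(=O)OC(C)(C)C)cc1OC | intermediate
9 | tert-butyl (6S)-6-{2-[(tert-butoxycarbonyl)(methyl)amino]ethyl}-6-(3,4-dimethoxyphenyl)-5-oxo-5,6,7,8-tetrahydroquinoline-8-carboxylate (both C-8 epimers) | COc1ccc([C@@]2(CCN(C)C(=O)OC(C)(C)C)CC(C(=O)OC(C)(C)C)c3ncccc3C2=O)cc1OC | intermediate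
10 | (6S)-6-(3,4-dimethoxyphenyl)-6-[2-(methylamino)ethyl]-5-oxo-5,6,7,8-tetrahydroquinoline-8-carboxylic acid (both C-8 epimers) | COc1ccc([C@@]2(CCNC)CC(C(=O)O)c3ncccc3C2=O)cc1OC | intermediate
11 | (6S)-6-(3,4-dimethoxyphenyl)-6-[2-(methylamino)ethyl]-7,8-dihydroquinolin-5(6H)-one | COc1ccc([C@@]2(CCNC)CCc3ncccc3C2=O)cc1OC | intermediate
12 | (6S)-6-(3,4-dimethoxyphenyl)-5-hydrazinylidene-6-[2-(methylamino)ethyl]-5,6,7,8-tetrahydroquinoline | COc1ccc([C@@]2(CCNC)CCc3ncccc3C2=NN)cc1OC | intermediate
13 | 2-[(6S)-6-(3,4-dimethoxyphenyl)-5,6,7,8-tetrahydroquinolin-6-yl]-N-methylethan-1-amine | COc1ccc([C@@]2(CCNC)CCc3ncccc3C2)cc1OC | intermediate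
14 | N-{2-[(6S)-6-(3,4-dimethoxyphenyl)-5,6,7,8-tetrahydroquinolin-6-yl]ethyl}-N-methylformamide | COc1ccc([C@@]2(CCN(C)C=O)CCc3ncccc3C2)cc1OC | target

**Step count and risks**

Total step count: 6. Longest linear sequence: 6 steps (from 1 or 2 to 14).

Steps most likely to fail:

Step 3. Enantioface discrimination may be insufficient, because the acyclic enolate can exist as an E/Z mixture, the ion pair may be loose and an uncatalysed background addition may compete. The enantiomeric purity may also erode through retro-Michael cleavage and re-addition during the basic ring closure. The fallback sets out from 6 and returns at 11. Ketone 6 and acrylate 7 are treated with KN(SiMe3)2 alone (THF, −78 → 0 °C), a racemic tandem Michael–SNAr annulation of the known type, to give racemic tert-butyl 6-{2-[(tert-butoxycarbonyl)(methyl)amino]ethyl}-6-(3,4-dimethoxyphenyl)-5-oxo-5,6,7,8-tetrahydroquinoline-8-carboxylate F1. Acidolysis and decarboxylation as in step 4 should lead through the racemic amino acid 6-(3,4-dimethoxyphenyl)-6-[2-(methylamino)ethyl]-5-oxo-5,6,7,8-tetrahydroquinoline-8-carboxylic acid F2 to racemic 6-(3,4-dimethoxyphenyl)-6-[2-(methylamino)ethyl]-7,8-dihydroquinolin-5(6H)-one F3. This base is resolved by fractional crystallisation with 2,3-bis[(4-methylbenzoyl)oxy]butanedioic acid (whichever enantiomer gives the less soluble salt of the S base) to the salt of the 6S amino ketone with that acid F4, from which aqueous NaOH sets 11 free.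

Step 5. Hydrazone formation at the carbonyl flanked by the quaternary centre may be slow or incomplete, and the strongly basic medium at 195 °C may cause aryl ether cleavage or retro-Michael-type ring opening before the hydrazone has formed. The fallback sets out from 11 and returns at 14. Amine 11 is formylated with ethyl formate to N-{2-[(6S)-6-(3,4-dimethoxyphenyl)-5-oxo-5,6,7,8-tetrahydroquinolin-6-yl]ethyl}-N-methylformamide F5. NaBH4 in MeOH reduces the ketone to N-{2-[(6S)-6-(3,4-dimethoxyphenyl)-5-hydroxy-5,6,7,8-tetrahydroquinolin-6-yl]ethyl}-N-methylformamide F6 (both C-5 epimers). 1,1'-Thiocarbonyldiimidazole (DMAP cat., 1,2-dichloroethane, 80 °C) converts this to O-[(6S)-6-(3,4-dimethoxyphenyl)-6-{2-[formyl(methyl)amino]ethyl}-5,6,7,8-tetrahydroquinolin-5-yl] 1H-imidazole-1-carbothioate F7. Bu3SnH with AIBN in toluene at 110 °C (Barton–McCombie deoxygenation through the pyridine-stabilised C-5 radical) should then give 14 directly.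

Step 2. The enolate may be alkylated at oxygen, the SN2 reaction with the β-amino bromide may be slow, and the enolate may attack the chloropyridine of a second molecule by intermolecular SNAr. The fallback sets out from 5 and returns at 6, so that the ketone is formed only after the side chain is in place. Commercial (3,4-dimethoxyphenyl)acetonitrile is alkylated with 5 (NaH, DMF, 0 °C → rt) to tert-butyl N-[3-cyano-3-(3,4-dimethoxyphenyl)propyl]-N-methylcarbamate F8. i-Bu2AlH (toluene, −78 °C, then aqueous acid work-up) gives tert-butyl N-[3-(3,4-dimethoxyphenyl)-4-oxobutyl]-N-methylcarbamate F9. Commercial 2-chloropyridine is lithiated with LiN(i-Pr)2 (THF, −78 °C) to 2-chloro-3-lithiopyridine F10, which adds to the aldehyde to give tert-butyl N-[4-(2-chloropyridin-3-yl)-3-(3,4-dimethoxyphenyl)-4-hydroxybutyl]-N-methylcarbamate F11 (diastereomer mixture). Oxidation with Dess–Martin periodinane (CH2Cl2, rt) gives 6.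

**Further compounds**

F1 | step 3 | tert-butyl 6-{2-[(tert-butoxycarbonyl)(methyl)amino]ethyl}-6-(3,4-dimethoxyphenyl)-5-oxo-5,6,7,8-tetrahydroquinoline-8-carboxylate (racemic, both C-8 epimers) | COc1ccc(C2(CCN(C)C(=O)OC(C)(C)C)CC(C(=O)OC(C)(C)C)c3ncccc3C2=O)cc1OC
F2 | step 3 | 6-(3,4-dimethoxyphenyl)-6-[2-(methylamino)ethyl]-5-oxo-5,6,7,8-tetrahydroquinoline-8-carboxylic acid (racemic, both C-8 epimers) | COc1ccc(C2(CCNC)CC(C(=O)O)c3ncccc3C2=O)cc1OC
F3 | step 3 | 6-(3,4-dimethoxyphenyl)-6-[2-(methylamino)ethyl]-7,8-dihydroquinolin-5(6H)-one (racemic) | COc1ccc(C2(CCNC)CCc3ncccc3C2=O)cc1OC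
F4 | step 3 | salt of (6S)-6-(3,4-dimethoxyphenyl)-6-[2-(methylamino)ethyl]-7,8-dihydroquinolin-5(6H)-one with one enantiomer of 2,3-bis[(4-methylbenzoyl)oxy]butanedioic acid (hand of the acid not drawn) | COc1ccc([C@@]2(CCNC)CCc3ncccc3C2=O)cc1OC.OC(=O)C(OC(=O)c1ccc(C)cc1)C(OC(=O)c1ccc(C)cc1)C(=O)O
F5 | step 5 | N-{2-[(6S)-6-(3,4-dimethoxyphenyl)-5-oxo-5,6,7,8-tetrahydroquinolin-6-yl]ethyl}-N-methylformamide | COc1ccc([C@@]2(CCN(C)C=O)CCc3ncccc3C2=O)cc1OC
F6 | step 5 | N-{2-[(6S)-6-(3,4-dimethoxyphenyl)-5-hydroxy-5,6,7,8-tetrahydroquinolin-6-yl]ethyl}-N-methylformamide (both C-5 epimers) | COc1ccc([C@@]2(CCN(C)C=O)CCc3ncccc3C2O)cc1OC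
F7 | step 5 | O-[(6S)-6-(3,4-dimethoxyphenyl)-6-{2-[formyl(methyl)amino]ethyl}-5,6,7,8-tetrahydroquinolin-5-yl] 1H-imidazole-1-carbothioate (both C-5 epimers) | COc1ccc([C@@]2(CCN(C)C=O)CCc3ncccc3C2OC(=S)n4ccnc4)cc1OC
F8 | step 2 | tert-butyl N-[3-cyano-3-(3,4-dimethoxyphenyl)propyl]-N-methylcarbamate (racemic) | COc1ccc(C(C#N)CCN(C)C(=O)OC(C)(C)C)cc1OC
F9 | step 2 | tert-butyl N-[3-(3,4-dimethoxyphenyl)-4-oxobutyl]-N-methylcarbamate (racemic) | COc1ccc(C(C=O)CCN(C)C(=O)OC(C)(C)C)cc1OC
F10 | step 2 | 2-chloro-3-lithiopyridine | [Li]c1cccnc1Cl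
F11 | step 2 | tert-butyl N-[4-(2-chloropyridin-3-yl)-3-(3,4-dimethoxyphenyl)-4-hydroxybutyl]-N-methylcarbamate (diastereomer mixture) | COc1ccc(C(CCN(C)C(=O)OC(C)(C)C)C(O)c2cccnc2Cl)cc1OC
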